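**Assumptions.** Positions are given in prostanoid numbering (C1 = ester carbon … C20), and the target is the (5E,7Z,12R,14Z) isomer encoded by the SMILES. The (S)-phosphoric acid is taken to deliver 12R by extrapolating the aldehyde allylboration model to this ketone; this sense is unproven, and if the first run gives 12S the (R)-catalyst is used with nothing else changed.

## Retrosynthetic overview

1. Target ⇐ des-bromo trienone: the C10–Br is installed last by nucleophilic 10,11-epoxidation and HBr opening/dehydration, which leaves the 14Z alkene and the diene untouched.
2. Des-bromo trienone ⇐ achiral 2-alkylidene-cyclopent-4-ene-1,3-dione + racemic α-pentylallyl-Bpin: one chiral-phosphoric-acid-catalysed allylboration makes C12–C13, sets C12 (R) and the 14Z alkene, and fixes 7Z by reacting at the carbonyl remote from the chain.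
3. Alkylidene-dione ⇐ Knoevenagel of cyclopent-4-ene-1,3-dione with methyl (E)-7-oxohept-5-enoate (from cross-metathesis); the boronate ⇐ one-pot double Matteson substitution of Cl2CH-Bpin.
4. Ring order: the only ring (the cyclopentene) is bought intact as the dione; there is no ring-forming step.

## Route

**Step 1**
Reactants: 1 methyl hex-5-enoate; 2 (E)-crotonaldehyde (5 equiv)
Product: 3 methyl (E)-7-oxohept-5-enoate
Conditions: Hoveyda–Grubbs II (2 mol%), CH2Cl2, 40 °C
Reagents that add atoms: none (all product atoms come from 1 and 2)
Why: olefin cross-metathesis of a terminal alkene with an electron-poor enal partner, which loses propene and gives the thermodynamically preferred E-enal.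

**Step 2**
Reactants: 4 cyclopent-4-ene-1,3-dione (added slowly); 3 (1.3 equiv)
Product: 5 methyl (5E)-7-(2,5-dioxocyclopent-3-en-1-ylidene)hept-5-enoate (achiral)
Conditions: ethylenediammonium diacetate (10 mol%), 4 Å MS, CH2Cl2, 0 °C → rt
Reagents that add atoms: none (all product atoms come from 3 and 4)
Why: Knoevenagel condensation at the doubly activated CH2 of the dione via the enal iminium (1,2-addition then loss of amine); the dione is symmetric so the new exocyclic alkene has no E/Z issue, and the oxa-6π closure that usually follows with enals is blocked because it would generate a cyclopentadienone.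

**Step 3**
Reactants: 6 2-(dichloromethyl)-4,4,5,5-tetramethyl-1,3,2-dioxaborolane; 7 n-pentylmagnesium bromide (1.0 equiv); 8 vinylmagnesium bromide (1.1 equiv)
Product: 9 rac-4,4,5,5-tetramethyl-2-(oct-1-en-3-yl)-1,3,2-dioxaborolane (α-pentylallyl-Bpin, racemic)
Conditions: 7, THF, −78 °C → rt; then 8, −78 °C → rt (one pot)
Reagents that add atoms: none (all product atoms come from 6, 7 and 8)
Why: two successive Matteson 1,2-metallate rearrangements (boronate "ate" formation, then carbon migration with chloride displacement) install pentyl and then vinyl on the same carbon; the racemate is all the next step needs, since this stereocentre is destroyed in the allyl transfer.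

**Step 4 (key step)**
Reactants: 5; 9 (2.5 equiv)
Product: 10 methyl (5E,7Z)-7-[(5R)-5-hydroxy-5-[(2Z)-oct-2-en-1-yl]-2-oxocyclopent-3-en-1-ylidene]hept-5-enoate, i.e. methyl (5E,7Z,12R,14Z)-12-hydroxy-9-oxoprosta-5,7,10,14-tetraenoate
Conditions: (S)-TRIP [(S)-3,3′-bis(2,4,6-triisopropylphenyl)-BINOL phosphoric acid] (10 mol%), 4 Å MS, toluene, −30 → 0 °C, dark; aq NaHCO3 work-up
Reagents that add atoms: none (the octenyl unit comes from 9)
Why: Proposed new method: a chiral-phosphoric-acid-catalysed, carbonyl-site- and enantioselective allylboration of one ketone of a 2-alkylidenecyclopent-4-ene-1,3-dione with a racemic α-substituted allyl-Bpin. The acid hydrogen-bonds to the pseudo-axial pinacol oxygen and raises boron Lewis acidity, so the electron-poor, non-enolisable ene-dione carbonyl enters a closed six-membered chair. γ-Attack of the CH2= terminus forms C12–C13 as the linear octenyl group, and the α-pentyl group sits pseudo-axial to avoid the pinacol methyls, so the new C14=C15 bond is Z. The catalyst pocket selects the carbonyl face (12R) and with it the matched enantiomer of 9, a kinetic resolution of the reagent, hence the excess. Attack is expected at the carbonyl cis to H7 rather than the one cis to the C6 chain, because pyramidalising the latter builds allylic 1,3-strain against C6–H and pushes the chain into the catalyst aryl wall; this site choice is what fixes 7Z, and it is a modest, unproven preference. The cyclic mechanism enforces 1,2- over 1,4/1,6-addition, and the remaining, more hindered and less electrophilic carbonyl does not react again. Closest known reaction type: phosphoric-acid-catalysed Z-selective allylboration of aldehydes with racemic α-substituted allyl pinacol boronates; the ketone (ene-dione) substrate and the selection between two carbonyls are new.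

**Step 5**
Reactants: 10
Product: 11 methyl (5E,7Z,14Z)-10,11-epoxy-12-hydroxy-9-oxoprosta-5,7,14-trienoate, oxirane cis to the C12 hydroxyl (10S,11R,12S). C12 is spatially unchanged; its label becomes S only because C11 now carries oxygen.
Conditions: 30% H2O2 (2 equiv), 1 M NaOH (0.3 equiv), MeOH, −30 → −10 °C
Reagents that add atoms: hydrogen peroxide, OO
Why: Weitz–Scheffer nucleophilic epoxidation, in which HOO⁻ adds to C11 (the unsubstituted endocyclic β-carbon, the most electrophilic site of such cross-conjugated dienones) anti to the octenyl group, while the electron-rich 14Z alkene and the ester are inert; the new epoxide centres are erased in step 6, so either diastereomer is acceptable.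

**Step 6**
Reactants: 11
Product: 12 Bromoclavulone III, methyl (5E,7Z,12R,14Z)-10-bromo-12-hydroxy-9-oxoprosta-5,7,10,14-tetraenoate
Conditions: 48% aq HBr (1.5 equiv), THF, 0 °C, short contact, dark; NaHCO3 quench
Reagents that add atoms: hydrogen bromide, Br
Why: acid-promoted opening of the α,β-epoxy ketone by bromide at C10 (α to the ketone), then β-elimination of the C11 hydroxyl through the enol (the standard epoxy ketone → α-halo enone conversion), which places Br on C10 without any electrophilic bromine that would attack the 14Z alkene or diene; C12 is not involved.

## Compound list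

1 | methyl hex-5-enoate | C=CCCCC(=O)OC | starting material
2 | (E)-crotonaldehyde | C/C=C/C=O | starting material
3 | methyl (E)-7-oxohept-5-enoate | O=C/C=C/CCCC(=O)OC | intermediate
4 | cyclopent-4-ene-1,3-dione | O=C1CC(=O)C=C1 | starting material
5 | methyl (5E)-7-(2,5-dioxocyclopent-3-en-1-ylidene)hept-5-enoate | O=C1C=CC(=O)C1=C/C=C/CCCC(=O)OC | intermediate
6 | 2-(dichloromethyl)-4,4,5,5-tetramethyl-1,3,2-dioxaborolane | ClC(Cl)B1OC(C)(C)C(C)(C)O1 | starting material
7 | n-pentylmagnesium bromide | CCCCC[Mg]Br | starting material
8 | vinylmagnesium bromide | C=C[Mg]Br | starting material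
9 | rac-4,4,5,5-tetramethyl-2-(oct-1-en-3-yl)-1,3,2-dioxaborolane | C=CC(CCCCC)B1OC(C)(C)C(C)(C)O1 | intermediate (racemic reagent)
10 | methyl (5E,7Z,12R,14Z)-12-hydroxy-9-oxoprosta-5,7,10,14-tetraenoate | CCCCC/C=C\C[C@@]1(O)C=CC(=O)/C1=C\C=C\CCCC(=O)OC | intermediate
11 | methyl (5E,7Z,14Z)-10,11-epoxy-12-hydroxy-9-oxoprosta-5,7,14-trienoate (epoxide cis to OH) | CCCCC/C=C\C[C@@]1(O)[C@@H]2O[C@@H]2C(=O)/C1=C\C=C\CCCC(=O)OC | intermediate
12 | Bromoclavulone III | CCCCC/C=C\C[C@@]1(O)C=C(Br)C(=O)/C1=C\C=C\CCCC(=O)OC | target

## Summary

Total steps: 6. Longest linear sequence: 5 (steps 1 → 2 → 4 → 5 → 6); step 3 is a one-step side branch.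

Steps most likely to fail, with fallbacks:

1. **Step 4 (proposed new allylboration).** Risks: the hindered secondary allyl-Bpin may be sluggish toward a ketone; addition at the other carbonyl gives the 7E isomer; ee or 14Z selectivity may be low; the facial sense is unproven. Fallback (known chemistry): mono-ketalise 4 to 4,4-dimethoxycyclopent-2-enone and run a 3,3′-Br2-BINOL-catalysed ketone allylboration with allyl-B(OiPr)2. Hydrolyse the ketal to (S)-4-allyl-4-hydroxycyclopent-2-enone, extend to the (Z)-octenyl chain by Ru-catalysed Z-selective cross-metathesis with 1-heptene, then attach 3 by LDA aldol and MsCl/Et3N dehydration, separating 7Z from 7E. The same epoxidation/HBr end-game follows.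

2. **Step 2 (Knoevenagel to 5).** Risks: base-sensitive dione 4 and the very electrophilic product 5 may oligomerise or give Michael bis-adducts. Fallback: mask the ring alkene as the cyclopentadiene Diels–Alder adduct of 4, condense that with 3, and release 5 by retro-Diels–Alder (flash vacuum pyrolysis).

3. **Step 6 (with step 5).** Risks: HOO⁻ may compete at C7; under HBr the tertiary, allylic C12–OH may ionise, or reversible bromide addition at C7 may scramble 7Z/7E. Fallback: carry bromine from the start by converting 4 to 4-bromocyclopent-4-ene-1,3-dione (Br2, then Et3N) and condensing with 3. Separate the alkylidene isomer whose chain is cis to the C–Br-flanked carbonyl, and run step 4 on it so that the allylboration is the last step and no epoxide or HBr touches the tertiary alcohol.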